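Late in Sunday's run the left-handed substrate reads 0 %, then 2 %, while the right-handed substrate still falls from 10 % to 3 %. The end excess asks how far the two hands have been drawn apart.

common to all: left-handed substrate 0.043 M; right-handed substrate 0.043 M
- Thursday's: partner 0.14 M; run made earlier
- Sunday's: partner 0.62 M; run made earlier
- north-west: partner 0.129 M; time 15 min
- west: partner 0.400 M; time 15 min

- Thursday's (time / min: right-handed substrate / %, left-handed substrate / %): 1.33: 46, 39; 4.00: 40, 26; 8.00: 35, 21; 10.0: 34, 17; 15.0: 28, 13
- Sunday's (time / min: right-handed substrate / %, left-handed substrate / %): 1.33: 34, 18; 2.50: 25, 6; 4.00: 17, 1; 8.00: 10, 0; 15.0: 3, 2

(readings scatter by 1.5 percentage points)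

- partner is single-handed; left-handed substrate and right-handed substrate are mirror images of each other, charged as a racemate, each of them at the stated concentration
- an excess is the difference of the two amounts in percent of their sum
- an excess is below zero if the other one leads
- the handed part of partner does not stay in what it makes, so the products of the two hands are mirror images too

- the flask that ends with the higher excess of right-handed substrate over left-handed substrate among what is left of the two, or "neither" when 2 percentage points or less lies between them (north-west / west / neither)
- excess of right-handed substrate over left-handed substrate among what is left of the two at the end, north-west
- excess of right-handed substrate over left-handed substrate among what is left of the two at the end, west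

Follow one substrate molecule of either hand. Each meets the same partner at each moment, so if nothing returns and each step is first order in both, the partner's history cancels. Call a hand's reach the natural logarithm of its charge over what is left. The left-handed reach is then a fixed multiple of the right-handed reach: the selectivity factor, read at 2.50 min on Sunday as 3.06. The lead, the logarithm of right-handed over left-handed substrate, equals the right-handed reach times this factor less one, and the lead gives the excess.

Is the lead per molar of partner charged one number? No: at 15.0 min it is 5.48 M⁻¹ on Thursday, from the two readings, and 9.34 M⁻¹ on Sunday, from the right-handed reading and the factor, Sunday's left-handed reading of 2 % lying close to the scatter of 1.5 percentage points. A straight line through these two values, against partner charged, gives leads of 0.696 for north-west and 3.03 for west, so this reckoning expects excesses of 33.5 % and 90.8 %.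

The forecast names west, with 34 % for north-west and 42 % for west, and so differs from this reckoning on west; its ground is that the “excess should therefore rise, peak, and eventually fall to zero”.

The flasks give west, with 38.0 % for north-west and 89.2 % for west.

    partner + left-handed substrate → left-handed product (k = 0.0240 M⁻¹ s⁻¹)
    partner + right-handed substrate → right-handed product (k = 0.00840 M⁻¹ s⁻¹)
    partner → decomposed reagent (k = 0.00120 s⁻¹)
    partner → decomposition product (k = 6.00 × 10⁻⁶ s⁻¹)

In west, partner passed into both products and decomposed reagent, and at 15.0 min left-handed substrate stood at 0.607 % and right-handed substrate at 10.7 % of the two charged together, partner at 25.5 % of its own charge. That right-handed amount and the factor 3.06 give an excess of 92.0 % for west, which shows 89.2 %. North-west read at 25 min holds 30.4 % right-handed substrate, which gives 47.2 %, and that flask shows 43.3 %.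

All runs were computed with constants of no real substance; scatter was added.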